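The constants were hidden, so I reckoned with what needs none: the ligand budget, incoming ligand charged per starting complex charged, 2.50 in summer, 1.00 in winter, 1.20 in Wednesday's run.

all flasks: starting complex 0.10 M

|  | incoming ligand | remark | time |
|---|---|---|---|
| Wednesday's | 0.12 M | run made earlier |  |
| Tuesday's | 0.37 M | run made earlier |  |
| winter | 0.100 M |  | 40 min |
| summer | 0.250 M |  | 40 min |

| run | time / min | complex with one exchanged / % | starting complex / % |
|---|---|---|---|
| Wednesday's | 2.50 | 25.1 | 31.8 |
| Wednesday's | 3.00 | 24.7 | 30.9 |
| Wednesday's | 5.00 | 24.5 | 28.1 |
| Wednesday's | 8.00 | 24.5 | 27.4 |
| Wednesday's | 12.0 | 23.7 | 27.3 |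
| Wednesday's | 20.0 | 24.1 | 27.4 |
| Wednesday's | 30.0 | 23.7 | 27.7 |
| Tuesday's | 2.50 | 4.3 | 1.4 |
| Tuesday's | 3.00 | 2.3 | 0.4 |
| Tuesday's | 5.00 | 0.6 | 0.1 |
| Tuesday's | 8.00 | 0 | 0 |
| Tuesday's | 12.0 | 0.3 | 0 |
| Tuesday's | 20.0 | 0.1 | 0 |
| Tuesday's | 30.0 | 0.1 | 0 |

(scatter of a reading: 0.3 percentage points)

- reactions considered so far: leaving ligand -> by-product carried off; starting complex + incoming ligand <-> leaving ligand + complex with one exchanged; complex with two exchanged + incoming ligand <-> leaving ligand + complex with three exchanged; complex with one exchanged <-> isomer of the product; complex with one exchanged + incoming ligand <-> leaving ligand + complex with two exchanged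

1. which of these holds the largest part of the starting complex at the end of winter (complex with one exchanged / starting complex / complex with three exchanged / complex with two exchanged)
2. which of these holds the largest part of the starting complex at the end of summer (complex with one exchanged / starting complex / complex with three exchanged / complex with two exchanged)
3. final complex with one exchanged in winter, as a percentage of the starting complex charged

In Wednesday's run the starting complex read 27.4% at 8.00 min and 27.7% at 30.0 min, yet in Tuesday's run it read 0% at 8.00 min. So I took the flat stretch as the end of the 0.12 M ligand charge, the limiting reagent. A flask whose ligand is used up obeys a ledger, since each complex carries the ligands it exchanged and the isomer carries one: budget minus two equals complex with three exchanged, less twice the starting complex, less complex with one exchanged, less isomer.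

Wednesday's readings at 20.0 min put isomer minus complex with three exchanged at 1.10%. Carrying that and 24.1% of complex with one exchanged into winter gave me 37.4% starting complex, which I committed to as the largest. In summer the ledger puts complex with three exchanged at 50.0% plus those positive terms, so I chose it. The weak link was whether summer's ligand is used up, but summer's 40 min is 5.00 times the 8.00 min at which Wednesday's run stood flat.

The forecast said starting complex in winter, with 27% complex with one exchanged, and complex with two exchanged in summer: “stopping at or below 50%, so two-exchanged narrowly leads”. On summer it differs from mine.

Winter ended with starting complex at 34.8% (I had 37.4%) and 25.4% complex with one exchanged. Summer ended with complex with three exchanged at 57.6%, against 36.1% complex with two exchanged, which is where the forecast and the flask part. Summer held 0.00947% of its own ligand charge at 40.0 min, and the ledger with budget 2.50, fed with summer's other final amounts, gives 57.6% complex with three exchanged.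

    leaving ligand → by-product carried off (k = 0.0303 s⁻¹)
    starting complex + incoming ligand ⇌ leaving ligand + complex with one exchanged (K = 1.90, k = 0.201 M⁻¹ s⁻¹)
    complex with two exchanged + incoming ligand ⇌ leaving ligand + complex with three exchanged (K = 2.41, k = 0.0629 M⁻¹ s⁻¹)
    complex with one exchanged ⇌ isomer of the product (K = 0.370, k = 0.0249 s⁻¹)
    complex with one exchanged + incoming ligand ⇌ leaving ligand + complex with two exchanged (K = 7.60, k = 0.252 M⁻¹ s⁻¹)

One more flask, winter's ligand on 0.040 M starting complex, has budget 2.50, the same as summer's, so I expected summer's ending. That flask gave 3.69% complex with one exchanged, 38.5% complex with two exchanged and 55.4% complex with three exchanged.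

The numbers in the tables come from a simulation from invented constants.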